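Count the E rather than the G, and work with the fraction of each reactant left.

all flasks: L 0.25 M

| flask | E | X | remark | time |
|---|---|---|---|---|
| ash | 0.14 M | 0.75 M | run made earlier |  |
| oak | 0.55 M | 0.75 M | run made earlier |  |
| cedar | 0.275 M | 1.5 M | run made earlier |  |
| flask | 0.275 M | 0.750 M |  | 4.0 d |

- ash (time / d: G / %, L / %): 0.333: 4.6, 95.9; 0.500: 7.2, 93.9; 0.833: 9.6, 90.9; 1.04: 11.3, 87.4; 1.67: 16.3, 84.3; 2.50: 19.5, 79.9; 4.00: 23.8, 77.2
- oak (time / d: G / %, L / %): 0.333: 17.3, 82.4; 0.500: 24.0, 76.3; 0.833: 34.5, 65.2; 1.04: 40.2, 60.0; 1.67: 53.0, 48.0; 2.50: 62.3, 37.2; 4.00: 73.2, 26.2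
- cedar (time / d: G / %, L / %): 0.333: 8.3, 91.7; 0.625: 15.2, 85.3; 1.04: 21.6, 78.4; 2.00: 32.4, 67.1; 4.00: 43.9, 56.4

(each reading ± 0.5 percentage points)



* amount of G in percent of the L charged, at 10 h, 30 h and 4.0 d

Ash stands at 23.8% G at 4.00 d and is bending over, although its E, spent one for one, would allow 56.0%, and two E per L would allow 28.0%, so we reckon with two E per L reacted. In the flask, two cL over cE is then 1.82, so E is the limiting reagent. With a rate k·cL·cE, the logarithm of one fraction left over the other changes at a steady slope, k times the difference between cE and two cL as charged. From oak's L at 4.00 d we get the two-E constant k, 1.14 /M/d, a reading that carries the scatter. The flask's slope is therefore 0.256 /d, and our reckoning gives 11.0%, 25.1% and 43.9%.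

The forecast reasons “Since X hardly matters, I read the course from cedar” and gives 10.4%, 24.5% and 44.3%, so ours is higher than the forecast at the first two times and lower at the last.

The flask gives 10.9%, 24.9% and 43.8%.

    L + E → Q + G (k = 0.0470 /M/h)
    E + Q ⇌ Z, settled at all times (K = 6200 /M)
    Q + X ⇌ D, settled at all times (K = 1.50 /M)
    X ⇌ J (K = 0.180, k = 0.130 /h)

At 4.00 d the flask holds 0.109 M of Z beside 0.110 M of G, with E down to 20.5% of its charge, and the half-life of L by the step to G, 11 d, is longer than the 2.2 d it has with the concentrations as charged. Our k times that E gives L a first-order loss of 0.0643 /d in the flask at that moment, and on ash the same k gives 23.9% G at 4.00 d, where the reading is 23.8%.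

All runs are simulated from invented constants, and the scatter is random.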